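A closed flask keeps its charge, so whatever is neither Z nor G is still in there, and that remainder can be followed from the readings.

| flask | Q | remark | time |
|---|---|---|---|
| south | 0.25 M | run made earlier |  |
| north | 1 M | run made earlier |  |
| flask | 0.50 M |  | 12 d |

- south (time / d: Z / %, G / %): 2.08: 12.1, 52.3; 4.00: 10.5, 57.6; 6.00: 9.8, 58.0; 8.00: 9.6, 58.0; 10.0: 9.5, 58.7; 12.0: 10.2, 59.6; 15.0: 10.1, 58.2
- north (time / d: Z / %, G / %): 2.08: 13.1, 50.6; 4.00: 10.8, 56.0; 6.00: 10.3, 57.0; 8.00: 11.1, 58.1; 10.0: 10.5, 58.5; 12.0: 11.3, 56.3; 15.0: 11.0, 57.0

(scatter of a reading: 0.5 percentage points)

- the numbers in the tables scatter by 0.5 percentage points (one standard deviation)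
- a reading or a percentage of Z counts all its forms, free or not
- the reaction counts as stopped when no species that holds the Q changes by six tenths of a point or more over the second half of the time

- at 12 d, what has stopped the reaction, if anything has (it is still moving / all of Q has reacted / forward and back rates have come level)
- Z at 12 d, in percent of the Q charged
- G at 12 d, in percent of the Q charged

— What do you reckon with?

The left share, not the yields. Averaging the south and north readings at 12.0 d and 15.0 d, 31.6% of the charge is neither Z nor G: that is the left share.

— Is it still moving?

Early, yes. The mean of both runs goes from 35.9% at 2.08 d to 32.5% at 6.00 d. The later step down to the left share is 0.90 percentage points, but a mean of two such readings itself scatters by 0.5 points, so I see no resolved drift.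

— You pooled two different charges. Why?

That is the weak spot. Over those two readings the left share of the north run stands 1.3 points above that of the south run, a hint of an effect of the charge and no more, with each of those two means scattering by 0.5 points. The flask's 0.50 M is the geometric middle of the two charges, so the pooled mean is my number for this flask at 12 d.

— And the forecast?

It says forward and back rates have come level, which is thermodynamic control in the usual term, with Z 10.3% and G 58%, because “Nothing drifts beyond the scatter from 6 to 15 d”. Those figures leave 31.7%.

The flask gives forward and back rates have come level, with Z 10.1% and G 58.2%.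

    Q ⇌ L (K = 0.430, k = 0.0350 h⁻¹)
    Q ⇌ G (K = 2.70, k = 0.0450 h⁻¹)
    L ⇌ Z (K = 1.00, k = 0.920 h⁻¹)
    Q + Z ⇌ E, settled at all times (K = 0.810 L mol⁻¹)

The flask's left share is 31.7% against the 31.6% read beforehand, and it holds Q 21.6%, L 9.28% and the Q bound in E, 0.811%. The back steps G to Q and L to Q together keep Q from being used up in this flask: the run without G to Q converts 99.8% of the Q instead of 78.4%, the one without L to Q converts 98.1%, and either removal changes what ends the reaction. The same flask read at 8.0 d has a left share of 31.7%.

The numbers in the tables were generated by integration with constants of no real substance, and the scatter is random.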